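**Strategy.** The route rests on cutting ring A (carbocycle C4a–C5–C6–C7–C8–C8a, isochromene numbering) between C6 and C7. The C8 ketone, the tertiary C7 hydroxyl α to it and the secondary C6 oxygen β to it form an α,β-dihydroxy ketone, the retron of an enediolate aldol. The precursor is an open-chain enynone: a 2-hydroxypropanoyl group on C8a and a CH2CHO arm on C4a, held cis on a tetrasubstituted alkene made by directed anti-carbomagnesiation. One chiral dinuclear zinc-catalysed step closes ring A and sets both stereocentres as the cis-diol. Ring B (pyran, O2–C3) is closed afterwards by 6-endo oxa-Michael addition.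

Key step: step 10

Remark on the chemistry: Grignard reagent 4 is used as the commercial E/Z mixture. Its double-bond geometry and the two carbinol centres made from it in step 4 are erased in steps 8 and 10, so 4–7 are drawn as the E isomer, and 8 and 13–15 are racemic and carry no descriptors at these centres. Atom labels (C1, O2, C3, C4, C4a, C5–C8, C8a) follow the isochromene numbering of the target; ring A is the carbocycle and ring B the pyran.

**Step 1**
Reactants: 1 4,4-diethoxybut-1-yne
Product: 3 5,5-diethoxypent-2-yn-1-ol, via lithium acetylide 2 (not isolated)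
Conditions: n-BuLi, THF, −78 °C; then (CH2O)n, −78 °C → rt
Reagents that add atoms: paraformaldehyde (as formaldehyde), C=O
Why: Acetylide hydroxymethylation (1,2-addition of the lithium acetylide to formaldehyde) should give the propargylic alcohol that later directs the carbometalation; no stereocentre is formed.

**Step 2**
Reactants: 3 5,5-diethoxypent-2-yn-1-ol; 4 prop-1-enylmagnesium bromide
Product: 6 (2Z)-5,5-diethoxy-3-iodo-2-[(1E)-prop-1-en-1-yl]pent-2-en-1-ol, via oxamagnesacycle 5 (not isolated)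
Conditions: 4 (3.5 equiv), THF/cyclohexane, reflux; then I2, THF, −78 °C → 0 °C
Reagents that add atoms: iodine, II
Why: Hydroxyl-directed anti-carbomagnesiation of the propargylic alkoxide puts the propenyl group on the proximal alkyne carbon (C8a) and magnesium on the distal one (C4a) inside a five-membered chelate, so iodinolysis with retention should fix the tetrasubstituted C4a=C8a geometry (iodine cis to CH2OH, acetal arm cis to propenyl).

**Step 3**
Reactants: 6 (2Z)-5,5-diethoxy-3-iodo-2-[(1E)-prop-1-en-1-yl]pent-2-en-1-ol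
Product: 7 tert-butyl{[(2Z)-5,5-diethoxy-3-iodo-2-[(1E)-prop-1-en-1-yl]pent-2-en-1-yl]oxy}diphenylsilane
Conditions: TBDPSCl, imidazole, CH2Cl2, 0 °C → rt
Reagents that add atoms: tert-butyl(chloro)diphenylsilane, CC(C)(C)[Si](Cl)(c1ccccc1)c1ccccc1
Why: Standard silylation of the primary allylic alcohol masks the future ring-B oxygen through the oxidation, aldol and acylation steps.

**Step 4**
Reactants: 7 tert-butyl{[(2Z)-5,5-diethoxy-3-iodo-2-[(1E)-prop-1-en-1-yl]pent-2-en-1-yl]oxy}diphenylsilane
Product: 8 (4E)-4-({[tert-butyl(diphenyl)silyl]oxy}methyl)-7,7-diethoxy-5-iodohept-4-ene-2,3-diol (racemic diastereomer mixture)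
Conditions: OsO4 (2 mol %), NMO, acetone/H2O, 0 °C → rt
Reagents that add atoms: osmium tetroxide (catalytic oxygen carrier), O=[Os](=O)(=O)=O; N-methylmorpholine N-oxide, C[N+]1([O-])CCOCC1; water, O
Why: Catalytic OsO4 dihydroxylation (Upjohn conditions) should take the electron-richer 1,2-disubstituted propenyl bond in preference to the hindered, iodine-bearing tetrasubstituted alkene; the two carbinol centres form without control and are erased later.

**Step 5**
Reactants: 9 3-(trimethylsilyl)prop-2-ynal; 10 tert-butyl (triphenylphosphoranylidene)acetate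
Product: 11 tert-butyl (2E)-5-(trimethylsilyl)pent-2-en-4-ynoate
Conditions: CH2Cl2, 0 °C → rt
Reagents that add atoms: none
Why: Wittig olefination with a stabilised ylide should give the (E)-enoate.

**Step 6**
Reactants: 11 tert-butyl (2E)-5-(trimethylsilyl)pent-2-en-4-ynoate
Product: 12 tert-butyl (2E)-pent-2-en-4-ynoate
Conditions: K2CO3 (cat.), MeOH, 0 °C
Reagents that add atoms: none
Why: Base-catalysed methanolysis of the C(sp)–Si bond frees the terminal alkyne without touching the tert-butyl ester.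

**Step 7**
Reactants: 8 (4E)-4-({[tert-butyl(diphenyl)silyl]oxy}methyl)-7,7-diethoxy-5-iodohept-4-ene-2,3-diol; 12 tert-butyl (2E)-pent-2-en-4-ynoate
Product: 13 tert-butyl (2E,6E)-7-({[tert-butyl(diphenyl)silyl]oxy}methyl)-6-(2,2-diethoxyethyl)-8,9-dihydroxydeca-2,6-dien-4-ynoate (diastereomer mixture)
Conditions: PdCl2(PPh3)2 (5 mol %), CuI (10 mol %), i-Pr2NH, THF, rt
Reagents that add atoms: none
Why: Sonogashira coupling of the alkenyl iodide proceeds with retention of alkene geometry and brings in C4, C3 and the whole acrylate side chain; it precedes the oxidation so that an α'-hydroxy β-iodo enone, which could close to a furan-3(2H)-one, is never formed.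

**Step 8**
Reactants: 13 tert-butyl (2E,6E)-7-({[tert-butyl(diphenyl)silyl]oxy}methyl)-6-(2,2-diethoxyethyl)-8,9-dihydroxydeca-2,6-dien-4-ynoate
Product: 14 tert-butyl (2E,6E)-7-({[tert-butyl(diphenyl)silyl]oxy}methyl)-6-(2,2-diethoxyethyl)-9-hydroxy-8-oxodeca-2,6-dien-4-ynoate (racemic)
Conditions: MnO2 (excess), CH2Cl2, rt
Reagents that add atoms: none
Why: Allylic oxidation with MnO2 should convert only the allylic C8 carbinol of the diol into the ketone, giving the 2-hydroxypropanoyl (α-hydroxy ketone) donor.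

**Step 9**
Reactants: 14 tert-butyl (2E,6E)-7-({[tert-butyl(diphenyl)silyl]oxy}methyl)-6-(2,2-diethoxyethyl)-9-hydroxy-8-oxodeca-2,6-dien-4-ynoate
Product: 15 tert-butyl (2E,6E)-7-({[tert-butyl(diphenyl)silyl]oxy}methyl)-9-hydroxy-8-oxo-6-(2-oxoethyl)deca-2,6-dien-4-ynoate (racemic)
Conditions: PPTS, acetone/H2O, 45 °C
Reagents that add atoms: water, O
Why: Mild acid-catalysed acetal hydrolysis unmasks the C6 aldehyde while the silyl ether and tert-butyl ester survive; the alkene stays in place because it is conjugated with the ketone and the alkyne.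

**Step 10**
Reactants: 15 tert-butyl (2E,6E)-7-({[tert-butyl(diphenyl)silyl]oxy}methyl)-9-hydroxy-8-oxo-6-(2-oxoethyl)deca-2,6-dien-4-ynoate
Product: 16 tert-butyl (2E)-5-[(4R,5R)-2-({[tert-butyl(diphenyl)silyl]oxy}methyl)-4,5-dihydroxy-4-methyl-3-oxocyclohex-1-en-1-yl]pent-2-en-4-ynoate
Conditions: ProPhenol (10 mol %, enantiomer that gives 16), Et2Zn (20 mol %), 4 Å MS, THF, −20 °C → 0 °C
Reagents that add atoms: none
Why: Proposed new method: the dinuclear zinc–ProPhenol alkoxide binds the α-hydroxy ketone of 15 through O7 and O8, removes the C7 proton and forms a chelated zinc enediolate while the second zinc holds the C6 aldehyde, so that C7 adds to the aldehyde carbon in a 6-(enolendo)-exo-trig closure of ring A; the closest known reaction type is the intermolecular direct aldol of α-hydroxy ketones (including 2-hydroxypropiophenone-type donors that give tertiary carbinols) with such dinuclear zinc catalysts, and the ring-closing version is not established. Because the C7 stereocentre of racemic 15 is erased in the enediolate, both enantiomers converge. The cis relation of the C6 and C7 oxygens should follow from a closed, metal-bridged (Zimmerman–Traxler-type) transition state in which the aldehyde oxygen lies gauche to C8 on the zinc assembly that carries the enediolate oxygens, which the short tether allows only with the C6 oxygen pseudo-axial, that is cis to O7. The absolute sense at C6 and C7 is set by the chiral ligand pocket; the ProPhenol enantiomer that delivers the required face is chosen by trial. The step needs enolisation at C7 and not at the acidic C5 methylene: bidentate binding of the hydroxy ketone favours the former, and the aldehyde enolate has no ring of workable size to close. Low temperature and molecular sieves are meant to suppress uncatalysed aldolisation and retro-aldol equilibration of the product.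

**Step 11**
Reactants: 17 5-methylbenzene-1,2,3-triol
Product: 18 6-methyl-2,2-diphenyl-1,3-benzodioxol-4-ol
Conditions: Ph2CCl2, Ph2O, 170 °C
Reagents that add atoms: dichlorodiphenylmethane, ClC(Cl)(c1ccccc1)c1ccccc1
Why: Ketalisation of two adjacent phenols of the symmetric triol leaves one terminal hydroxyl free, which singles out the oxygen that becomes the methyl ether.

**Step 12**
Reactants: 18 6-methyl-2,2-diphenyl-1,3-benzodioxol-4-ol
Product: 19 4-hydroxy-6-methyl-2,2-diphenyl-1,3-benzodioxole-5-carbaldehyde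
Conditions: MgCl2, Et3N, (CH2O)n, MeCN, reflux; aq. HCl work-up
Reagents that add atoms: paraformaldehyde (as formaldehyde), C=O
Why: Magnesium phenoxide-mediated ortho-formylation (Casnati–Skattebøl reaction) is specific for the position ortho to the free phenol, here the only open one, between OH and CH3.

**Step 13**
Reactants: 19 4-hydroxy-6-methyl-2,2-diphenyl-1,3-benzodioxole-5-carbaldehyde
Product: 20 4-methoxy-6-methyl-2,2-diphenyl-1,3-benzodioxole-5-carbaldehyde
Conditions: MeI, K2CO3, DMF, rt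
Reagents that add atoms: iodomethane, CI
Why: Williamson O-methylation of the salicylaldehyde hydroxyl installs the 2-methoxy group.

**Step 14**
Reactants: 20 4-methoxy-6-methyl-2,2-diphenyl-1,3-benzodioxole-5-carbaldehyde
Product: 21 4-methoxy-6-methyl-2,2-diphenyl-1,3-benzodioxole-5-carboxylic acid
Conditions: NaClO2, NaH2PO4, 2-methylbut-2-ene, t-BuOH/H2O, rt
Reagents that add atoms: sodium chlorite, [Na+].[O-]Cl=O
Why: Pinnick oxidation converts the hindered aldehyde into the acid without attacking the electron-rich ring, 2-methylbut-2-ene trapping the HOCl formed.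

**Step 15**
Reactants: 16 tert-butyl (2E)-5-[(4R,5R)-2-({[tert-butyl(diphenyl)silyl]oxy}methyl)-4,5-dihydroxy-4-methyl-3-oxocyclohex-1-en-1-yl]pent-2-en-4-ynoate; 21 4-methoxy-6-methyl-2,2-diphenyl-1,3-benzodioxole-5-carboxylic acid
Product: 23 (1R,6R)-3-[(3E)-5-tert-butoxy-5-oxopent-3-en-1-yn-1-yl]-4-({[tert-butyl(diphenyl)silyl]oxy}methyl)-6-hydroxy-6-methyl-5-oxocyclohex-3-en-1-yl 4-methoxy-6-methyl-2,2-diphenyl-1,3-benzodioxole-5-carboxylate, via acid chloride 22 (not isolated)
Conditions: 21, (COCl)2, DMF (cat.), CH2Cl2, 0 °C → rt, evaporate; then 16, DMAP, Et3N, CH2Cl2, 0 °C → rt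
Reagents that add atoms: none
Why: DMAP-catalysed acylation with the acid chloride should take the secondary C6 hydroxyl and not the hindered tertiary C7 hydroxyl, leaves both stereocentres untouched and blocks retro-aldol opening of ring A in the later steps.

**Step 16**
Reactants: 23 (1R,6R)-3-[(3E)-5-tert-butoxy-5-oxopent-3-en-1-yn-1-yl]-4-({[tert-butyl(diphenyl)silyl]oxy}methyl)-6-hydroxy-6-methyl-5-oxocyclohex-3-en-1-yl 4-methoxy-6-methyl-2,2-diphenyl-1,3-benzodioxole-5-carboxylate
Product: 25 (6R,7R)-3-[(1E)-3-tert-butoxy-3-oxoprop-1-en-1-yl]-7-hydroxy-7-methyl-8-oxo-5,6,7,8-tetrahydro-1H-isochromen-6-yl 4-methoxy-6-methyl-2,2-diphenyl-1,3-benzodioxole-5-carboxylate, via allylic alcohol 24 (not isolated)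
Conditions: TBAF (1.5 equiv), AcOH (1.0 equiv), THF, 0 °C → rt
Reagents that add atoms: none
Why: Fluoride desilylation frees the C1 oxygen, which should add 6-endo-dig to alkyne carbon C3 (oxa-Michael 1,6-addition to the C8 enone) and, after protonation at C4, give the fully conjugated pyran ring B.

**Step 17**
Reactants: 25 (6R,7R)-3-[(1E)-3-tert-butoxy-3-oxoprop-1-en-1-yl]-7-hydroxy-7-methyl-8-oxo-5,6,7,8-tetrahydro-1H-isochromen-6-yl 4-methoxy-6-methyl-2,2-diphenyl-1,3-benzodioxole-5-carboxylate
Product: 26 (2E)-3-[(6R,7R)-6-[(3,4-dihydroxy-2-methoxy-6-methylbenzoyl)oxy]-7-hydroxy-7-methyl-8-oxo-5,6,7,8-tetrahydro-1H-isochromen-3-yl]prop-2-enoic acid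
Conditions: TFA/CH2Cl2/H2O (10:10:1), 0 °C → rt
Reagents that add atoms: none
Why: Acidolysis removes the diphenylmethylene ketal (as benzophenone) and the tert-butyl ester (as isobutene) in one operation; the push–pull dienyl ether of ring B and the hindered aryl ester should tolerate the acid.

**Compound list**

1 | 4,4-diethoxybut-1-yne | C#CCC(OCC)OCC | starting material
2 | lithium 4,4-diethoxybut-1-yn-1-ide | [Li]C#CCC(OCC)OCC | intermediate
3 | 5,5-diethoxypent-2-yn-1-ol | OCC#CCC(OCC)OCC | intermediate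
4 | (E)-prop-1-en-1-ylmagnesium bromide | C/C=C/[Mg]Br | starting material
5 | 3-(2,2-diethoxyethyl)-4-[(E)-prop-1-enyl]-2,5-dihydro-1,2-oxamagnesole | CCOC(CC1=C(CO[Mg]1)/C=C/C)OCC | intermediate
6 | (2Z)-5,5-diethoxy-3-iodo-2-[(1E)-prop-1-en-1-yl]pent-2-en-1-ol | OC/C(=C(\I)CC(OCC)OCC)/C=C/C | intermediate
7 | tert-butyl{[(2Z)-5,5-diethoxy-3-iodo-2-[(1E)-prop-1-en-1-yl]pent-2-en-1-yl]oxy}diphenylsilane | CC(C)(C)[Si](c1ccccc1)(c1ccccc1)OC/C(=C(\I)CC(OCC)OCC)/C=C/C | intermediate
8 | (4E)-4-({[tert-butyl(diphenyl)silyl]oxy}methyl)-7,7-diethoxy-5-iodohept-4-ene-2,3-diol | CC(O)C(O)/C(CO[Si](c1ccccc1)(c1ccccc1)C(C)(C)C)=C(/I)CC(OCC)OCC | intermediate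
9 | 3-(trimethylsilyl)prop-2-ynal | C[Si](C)(C)C#CC=O | starting material
10 | tert-butyl (triphenylphosphoranylidene)acetate | CC(C)(C)OC(=O)C=P(c1ccccc1)(c1ccccc1)c1ccccc1 | starting material
11 | tert-butyl (2E)-5-(trimethylsilyl)pent-2-en-4-ynoate | C[Si](C)(C)C#C/C=C/C(=O)OC(C)(C)C | intermediate
12 | tert-butyl (2E)-pent-2-en-4-ynoate | C#C/C=C/C(=O)OC(C)(C)C | intermediate
13 | tert-butyl (2E,6E)-7-({[tert-butyl(diphenyl)silyl]oxy}methyl)-6-(2,2-diethoxyethyl)-8,9-dihydroxydeca-2,6-dien-4-ynoate | CC(O)C(O)/C(CO[Si](c1ccccc1)(c1ccccc1)C(C)(C)C)=C(/C#C/C=C/C(=O)OC(C)(C)C)CC(OCC)OCC | intermediate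
14 | tert-butyl (2E,6E)-7-({[tert-butyl(diphenyl)silyl]oxy}methyl)-6-(2,2-diethoxyethyl)-9-hydroxy-8-oxodeca-2,6-dien-4-ynoate | CC(O)C(=O)/C(CO[Si](c1ccccc1)(c1ccccc1)C(C)(C)C)=C(/C#C/C=C/C(=O)OC(C)(C)C)CC(OCC)OCC | intermediate
15 | tert-butyl (2E,6E)-7-({[tert-butyl(diphenyl)silyl]oxy}methyl)-9-hydroxy-8-oxo-6-(2-oxoethyl)deca-2,6-dien-4-ynoate | CC(O)C(=O)/C(CO[Si](c1ccccc1)(c1ccccc1)C(C)(C)C)=C(/C#C/C=C/C(=O)OC(C)(C)C)CC=O | intermediate
16 | tert-butyl (2E)-5-[(4R,5R)-2-({[tert-butyl(diphenyl)silyl]oxy}methyl)-4,5-dihydroxy-4-methyl-3-oxocyclohex-1-en-1-yl]pent-2-en-4-ynoate | O[C@@H]1CC(C#C/C=C/C(=O)OC(C)(C)C)=C(CO[Si](c2ccccc2)(c2ccccc2)C(C)(C)C)C(=O)[C@]1(C)O | intermediate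
17 | 5-methylbenzene-1,2,3-triol | Cc1cc(O)c(O)c(O)c1 | starting material
18 | 6-methyl-2,2-diphenyl-1,3-benzodioxol-4-ol | Cc1cc(O)c2OC(c3ccccc3)(c3ccccc3)Oc2c1 | intermediate
19 | 4-hydroxy-6-methyl-2,2-diphenyl-1,3-benzodioxole-5-carbaldehyde | Cc1cc2OC(c3ccccc3)(c3ccccc3)Oc2c(O)c1C=O | intermediate
20 | 4-methoxy-6-methyl-2,2-diphenyl-1,3-benzodioxole-5-carbaldehyde | COc1c2OC(c3ccccc3)(c3ccccc3)Oc2cc(C)c1C=O | intermediate
21 | 4-methoxy-6-methyl-2,2-diphenyl-1,3-benzodioxole-5-carboxylic acid | COc1c2OC(c3ccccc3)(c3ccccc3)Oc2cc(C)c1C(=O)O | intermediate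
22 | 4-methoxy-6-methyl-2,2-diphenyl-1,3-benzodioxole-5-carbonyl chloride | COc1c2OC(c3ccccc3)(c3ccccc3)Oc2cc(C)c1C(=O)Cl | intermediate
23 | (1R,6R)-3-[(3E)-5-tert-butoxy-5-oxopent-3-en-1-yn-1-yl]-4-({[tert-butyl(diphenyl)silyl]oxy}methyl)-6-hydroxy-6-methyl-5-oxocyclohex-3-en-1-yl 4-methoxy-6-methyl-2,2-diphenyl-1,3-benzodioxole-5-carboxylate | COc1c2OC(c3ccccc3)(c3ccccc3)Oc2cc(C)c1C(=O)O[C@@H]1CC(C#C/C=C/C(=O)OC(C)(C)C)=C(CO[Si](c2ccccc2)(c2ccccc2)C(C)(C)C)C(=O)[C@]1(C)O | intermediate
24 | (1R,6R)-3-[(3E)-5-tert-butoxy-5-oxopent-3-en-1-yn-1-yl]-6-hydroxy-4-(hydroxymethyl)-6-methyl-5-oxocyclohex-3-en-1-yl 4-methoxy-6-methyl-2,2-diphenyl-1,3-benzodioxole-5-carboxylate | COc1c2OC(c3ccccc3)(c3ccccc3)Oc2cc(C)c1C(=O)O[C@@H]1CC(C#C/C=C/C(=O)OC(C)(C)C)=C(CO)C(=O)[C@]1(C)O | intermediate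
25 | (6R,7R)-3-[(1E)-3-tert-butoxy-3-oxoprop-1-en-1-yl]-7-hydroxy-7-methyl-8-oxo-5,6,7,8-tetrahydro-1H-isochromen-6-yl 4-methoxy-6-methyl-2,2-diphenyl-1,3-benzodioxole-5-carboxylate | COc1c2OC(c3ccccc3)(c3ccccc3)Oc2cc(C)c1C(=O)O[C@@H]1CC2=C(COC(/C=C/C(=O)OC(C)(C)C)=C2)C(=O)[C@]1(C)O | intermediate
26 | (2E)-3-[(6R,7R)-6-[(3,4-dihydroxy-2-methoxy-6-methylbenzoyl)oxy]-7-hydroxy-7-methyl-8-oxo-5,6,7,8-tetrahydro-1H-isochromen-3-yl]prop-2-enoic acid | COc1c(O)c(O)cc(C)c1C(=O)O[C@@H]1CC2=C(COC(/C=C/C(=O)O)=C2)C(=O)[C@]1(C)O | target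

**Step count.** Total: 17 steps. Longest linear sequence: 11 steps (1–4, 7–10, 15–17).

**Steps most likely to fail**

1. Step 10 (proposed new method). What may go wrong: poor facial discrimination in the ring-closing setting, a trans-selective or uncatalysed background aldolisation, or retro-aldol equilibration. Fallback with known chemistry, from 8 back to 16:
   - Swern oxidation of diol 8 ((COCl)2, DMSO, Et3N, −78 °C) gives the diketo acetal F1.
   - PPTS in aqueous acetone gives the diketo aldehyde F2.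
   - An enantioselective carbene-catalysed crossed aldehyde–ketone benzoin cyclisation (aminoindanol-derived N-pentafluorophenyl triazolium tetrafluoroborate, Et3N, toluene) joins C6 to C7 and gives the hydroxy dione F3 with the tertiary C7 carbinol set by the catalyst.
   - Corey–Bakshi–Shibata reduction ((S)-Me-CBS, catecholborane, −78 °C) of the saturated C6 ketone, which is far more accessible than the hindered conjugated C8 ketone, gives the iodo diol F4 under reagent control.
   - Sonogashira coupling of F4 with 12 returns to 16.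

2. Step 2. What may go wrong: slow or unselective carbomagnesiation with the β-substituted alkenyl Grignard reagent, so that protonolysis or regioisomeric addition competes. Fallback, from 3 back to 7:
   - The three-carbon unit is introduced as an sp3 nucleophile: allylmagnesium bromide (Et2O/THF, rt), the most reactive partner in this directed addition, then I2, gives the allyl iodo alcohol F5.
   - Silylation as in step 3 gives the allyl silyl ether F6.
   - Ruthenium hydride-catalysed alkene isomerisation (RuHCl(CO)(PPh3)3, toluene, 80 °C) moves the terminal double bond into conjugation and gives 7.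

3. Step 16. What may go wrong: 5-exo attack at C4 (ester-directed conjugate addition) or base-induced β-elimination of the aryl carboxylate from C6. Fallback, from 23 back to 25: the silyl ether is cleaved under acidic conditions (HF·pyridine, THF) and the allylic alcohol 24 is isolated. The ring is then closed by π-acid activation of the alkyne instead of alkoxide addition, a 6-endo hydroalkoxylation with (Ph3P)AuNTf2 (2 mol %) in CH2Cl2, giving 25 with no base present.

**Further compounds**

F1 | step 10 | (4E)-4-({[tert-butyl(diphenyl)silyl]oxy}methyl)-7,7-diethoxy-5-iodohept-4-ene-2,3-dione | CC(=O)C(=O)/C(CO[Si](c1ccccc1)(c1ccccc1)C(C)(C)C)=C(/I)CC(OCC)OCC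
F2 | step 10 | (3E)-4-({[tert-butyl(diphenyl)silyl]oxy}methyl)-3-iodo-5,6-dioxohept-3-enal | CC(=O)C(=O)/C(CO[Si](c1ccccc1)(c1ccccc1)C(C)(C)C)=C(/I)CC=O
F3 | step 10 | (6R)-2-({[tert-butyl(diphenyl)silyl]oxy}methyl)-6-hydroxy-3-iodo-6-methylcyclohex-2-ene-1,5-dione | O=C1CC(I)=C(CO[Si](c2ccccc2)(c2ccccc2)C(C)(C)C)C(=O)[C@]1(C)O
F4 | step 10 | (5R,6R)-2-({[tert-butyl(diphenyl)silyl]oxy}methyl)-5,6-dihydroxy-3-iodo-6-methylcyclohex-2-en-1-one | O[C@@H]1CC(I)=C(CO[Si](c2ccccc2)(c2ccccc2)C(C)(C)C)C(=O)[C@]1(C)O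
F5 | step 2 | (2Z)-5,5-diethoxy-3-iodo-2-(prop-2-en-1-yl)pent-2-en-1-ol | OC/C(CC=C)=C(\I)CC(OCC)OCC
F6 | step 2 | tert-butyl{[(2Z)-5,5-diethoxy-3-iodo-2-(prop-2-en-1-yl)pent-2-en-1-yl]oxy}diphenylsilane | CC(C)(C)[Si](c1ccccc1)(c1ccccc1)OC/C(CC=C)=C(\I)CC(OCC)OCC
F0 | step 16 | none | none
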